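The synthesis rests on cutting the N1–C2 bond of the pyrrole ring. The feature exploited is the N1–C2(Br) unit. A carbon attached to both the ring nitrogen and a bromine corresponds to the CBr2 end of a 1,1-dibromoalkene sitting next to a sulfonanilide N–H on the benzene ring. Metal-free treatment with Cs2CO3 should join N1 to C2, close the five-membered ring and spend just one of the geminal bromines. Its twin stays on C2, and the C4 and C7 bromines are not disturbed. The precursor is N-[3,6-dibromo-2-(2,2-dibromovinyl)phenyl]methanesulfonamide. C3 emerges as C–H and is chlorinated last, once the mesyl group is gone.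

Key step: step 3

Assumption: the ring closure is drawn through the 1-bromoalkyne; if direct addition–elimination at the CBr2 carbon operates instead, product and mass balance are the same.

Step 1
Reactants: 1 3,6-dibromo-2-fluorobenzaldehyde; 2 methanesulfonamide
Product: 3 N-(3,6-dibromo-2-formylphenyl)methanesulfonamide
Conditions: MsNH2 (1.5 equiv), K2CO3 (3 equiv), DMSO, 80 °C; aqueous work-up at pH 4
Reagents that add atoms: methanesulfonamide (compound 2), CS(N)(=O)=O
Why: Nucleophilic aromatic substitution by addition–elimination, in which the sulfonamide anion attacks the C–F carbon that lies ortho to the formyl group and is further activated inductively by the adjacent bromine, fluoride leaves far faster than the bromide at the other ortho position, and the acidic product rests as its unreactive nitrogen anion until work-up, which also reverses any condensation at the aldehyde.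

Step 2
Reactants: 3 N-(3,6-dibromo-2-formylphenyl)methanesulfonamide; 4 carbon tetrabromide
Product: 5 N-[3,6-dibromo-2-(2,2-dibromovinyl)phenyl]methanesulfonamide
Conditions: PPh3 (4 equiv), CBr4 (2 equiv), CH2Cl2, 0 °C, 15 min; then 3, 0 °C to rt
Reagents that add atoms: carbon tetrabromide (compound 4), BrC(Br)(Br)Br
Why: Ramirez dibromoolefination (first stage of the Corey–Fuchs sequence), a Wittig reaction of the preformed dibromomethylene ylide that is known to accept di-ortho-substituted benzaldehydes, aryl bromides and sulfonamide N–H groups, with the excess of reagent covering any ylide lost to the acidic N–H.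

Step 3
Reactants: 5 N-[3,6-dibromo-2-(2,2-dibromovinyl)phenyl]methanesulfonamide
Product: 7 2,4,7-tribromo-1-(methylsulfonyl)-1H-indole, via 1-bromoalkyne 6 (not isolated)
Conditions: Cs2CO3 (2.5 equiv), dry DMF, 70 °C, N2
Reagents that add atoms: none
Why: Cs2CO3 deprotonates the sulfonamide and then removes the vinylic hydrogen together with the bromine anti to it (E2 dehydrobromination), which should give 1-bromoalkyne 6 and relieve the twist forced on the dibromovinyl group by its two ortho neighbours. The nitrogen anion adds to the bromine-bearing alkyne carbon, closing the pyrrole ring in the 5-endo-dig mode, and the resulting C3 carbanion is protonated by hydrogen carbonate; direct addition–elimination at the CBr2 carbon (5-endo-trig, then loss of bromide) would end at the same product. The closest known reaction type is the transition-metal-free, carbonate-mediated cyclisation of ortho-(gem-dibromovinyl)-N-sulfonylanilines to 2-bromoindoles. Untethered nucleophiles tend to add to the far carbon of a 1-bromoalkyne, but here that would be a 4-exo closure to a strained four-membered ring, so the ortho tether directs nitrogen to C2. The step needs vinylic C–Br to react in preference to aryl C–Br and only one geminal bromine to leave: no metal is present that could insert into C4–Br or C7–Br, neither aryl bromide is activated for substitution by carbonate or the sulfonamide anion, and after the single internal nucleophile is used up the surviving C2–Br has no partner left. No stereocentre is created.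

Step 4
Reactants: 7 2,4,7-tribromo-1-(methylsulfonyl)-1H-indole
Product: 8 2,4,7-tribromo-1H-indole
Conditions: LiOH·H2O (3 equiv), THF/H2O 3:1, 40 °C, dark; pH 7 phosphate buffer work-up; used promptly
Reagents that add atoms: none
Why: Base hydrolysis of an N-sulfonylindole, helped by the good leaving-group quality of the tribrominated indolide and by the squeeze on the mesyl group between the C2 and C7 bromines, so that hydroxide should release it either by attack at sulfur or by the sulfene (E1cB) path, while the alcohol-free medium prevents formation of an alkyl mesylate that could alkylate N1 and the three C–Br bonds are inert at this temperature.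

Step 5
Reactants: 8 2,4,7-tribromo-1H-indole
Product: 9 2,4,7-tribromo-3-chloro-1H-indole
Conditions: NCS (1.05 equiv), dry DMF, 0 °C to rt, dark
Reagents that add atoms: N-chlorosuccinimide, O=C1CCC(=O)N1Cl
Why: Electrophilic aromatic chlorination of an N–H indole, in which C3 is the enamine-type carbon and the only unsubstituted pyrrole position, the benzene ring is deactivated by two bromines, and one equivalent of NCS under dry conditions should stop at the monochloride.

Compound list
1 | 3,6-dibromo-2-fluorobenzaldehyde | O=Cc1c(F)c(Br)ccc1Br | starting material
2 | methanesulfonamide | CS(N)(=O)=O | starting material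
3 | N-(3,6-dibromo-2-formylphenyl)methanesulfonamide | CS(=O)(=O)Nc1c(Br)ccc(Br)c1C=O | intermediate
4 | carbon tetrabromide | BrC(Br)(Br)Br | starting material
5 | N-[3,6-dibromo-2-(2,2-dibromovinyl)phenyl]methanesulfonamide | CS(=O)(=O)Nc1c(Br)ccc(Br)c1C=C(Br)Br | intermediate
6 | N-[3,6-dibromo-2-(bromoethynyl)phenyl]methanesulfonamide | CS(=O)(=O)Nc1c(Br)ccc(Br)c1C#CBr | intermediate
7 | 2,4,7-tribromo-1-(methylsulfonyl)-1H-indole | CS(=O)(=O)n1c(Br)cc2c(Br)ccc(Br)c21 | intermediate
8 | 2,4,7-tribromo-1H-indole | Brc1cc2c(Br)ccc(Br)c2[nH]1 | intermediate
9 | 2,4,7-tribromo-3-chloro-1H-indole | Clc1c(Br)[nH]c2c(Br)ccc(Br)c12 | target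

Total step count: 5. Longest linear sequence: 5 steps (1 to 3 to 5 to 7 to 8 to 9).

Steps most likely to fail

Step 3. The closure may stall after dehydrobromination, because the nitrogen anion is electron-poor and crowded by the neighbouring aryl bromine. Prolonged heating then invites halophilic loss of the alkynyl bromine or hydration of the triple bond. The fallback sets out from 3 and comes back at target 9. It installs the C2 bromine by electrophilic substitution instead of carrying it through the ring closure.
- Ohira–Bestmann homologation of 3 (dimethyl (1-diazo-2-oxopropyl)phosphonate, K2CO3, MeOH, rt) should give N-(3,6-dibromo-2-ethynylphenyl)methanesulfonamide F1.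
- Bu4NF in refluxing THF should bring about the familiar 5-endo-dig cyclisation of a 2-ethynyl sulfonanilide to 4,7-dibromo-1-(methylsulfonyl)-1H-indole F2. The same pot should strip the mesyl group to give 4,7-dibromo-1H-indole F3.
- NCS in DMF chlorinates C3 to give 4,7-dibromo-3-chloro-1H-indole F4.
- NBS (1 equiv, DMF, 0 °C) then brominates the one pyrrole position left, C2, to give 9.

Step 1. The sulfonamide anion is a weak nucleophile, so the displacement may need temperatures at which the aldehyde is consumed by condensation. This includes aldol-type attack of the mesyl methyl group on the neighbouring formyl group. The fallback sets out from 1 and comes back at 3, separating C–N bond formation from sulfonylation.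
- Ammonia, a smaller and stronger nucleophile (NH3, DMSO, sealed vessel, 90 °C), should give 2-amino-3,6-dibromobenzaldehyde F5. Aqueous work-up reverses any condensation at the formyl group.
- N-sulfonylation with MsCl in pyridine (0 to 40 °C) then gives 3.

Step 2. Proton transfer from the acidic sulfonamide N–H to the ylide, together with slow addition to a carbonyl group shielded on both sides, may leave the olefination incomplete. The fallback sets out from 3 and comes back at 5, replacing the phosphorus ylide by a copper-catalysed olefination of a hydrazone.
- Hydrazine hydrate in EtOH at rt should give N-{3,6-dibromo-2-[(E)-hydrazinylidenemethyl]phenyl}methanesulfonamide F6.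
- CBr4 with CuCl (10 mol %) and aqueous NH3 in DMSO at rt should convert the hydrazone carbon into the dibromoalkene 5 with loss of nitrogen. The aryl bromides should not react at this temperature.

Further compounds
F1 | step 3 | N-(3,6-dibromo-2-ethynylphenyl)methanesulfonamide | CS(=O)(=O)Nc1c(Br)ccc(Br)c1C#C
F2 | step 3 | 4,7-dibromo-1-(methylsulfonyl)-1H-indole | CS(=O)(=O)n1ccc2c(Br)ccc(Br)c21
F3 | step 3 | 4,7-dibromo-1H-indole | Brc1ccc(Br)c2[nH]ccc12
F4 | step 3 | 4,7-dibromo-3-chloro-1H-indole | Clc1c[nH]c2c(Br)ccc(Br)c12
F5 | step 1 | 2-amino-3,6-dibromobenzaldehyde | Nc1c(Br)ccc(Br)c1C=O
F6 | step 2 | N-{3,6-dibromo-2-[(E)-hydrazinylidenemethyl]phenyl}methanesulfonamide | CS(=O)(=O)Nc1c(Br)ccc(Br)c1/C=N/N
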